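Ring locants: C1 (C=O), C2 (C–CH3) and C3 (epoxide), C4 (CH2), C5 (CH with side chain), C6 (CH–O-tigloyl); C7 carries the exocyclic =CH2. The route exploits that C2–C3, C4, C5 and C7=CH2 form a masked 1,5-diene, a 4-vinylcyclohexene. The cyclohexane ring is therefore cut at C4–C5. One nickel(0)-mediated reductive allyl–allyl coupling closes the carbocycle, sets C5, places the C2=C3 and C7=CH2 double bonds, and funnels E/Z and epimer mixtures into one isomer. Its precursor is an acyclic L-tartrate acetonide (O–C1, O–C6) carrying a methyl-substituted allylic bromide arm and a Morita–Baylis–Hillman-derived 2-acylallyl bromide arm with the complete prenyl ketone chain.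

Key step: step 9

Remark: 1, 6 and 16 are assumed to be commercial. Stereo-elements that step 8 or step 9 erases (carbinol centres of 4, 5 and 10, double-bond geometries of 11 and 12) are carried as mixtures and left undefined in the SMILES.

Step 1
Reactants: 1 dimethyl 2,3-O-isopropylidene-L-tartrate
Product: 2 bis-Weinreb amide of 2,3-O-isopropylidene-L-tartaric acid
Conditions: MeNH(OMe)·HCl, i-PrMgCl, THF, −20 to 0 °C
Reagents that add atoms: N,O-dimethylhydroxylamine hydrochloride, CNOC.Cl
Why: Aminolysis of both esters by the chloromagnesium amide (Weinreb amide formation) is fast at low temperature and leaves the two dioxolane stereocentres, which become C1 and C6, untouched.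

Step 2
Reactants: 2 bis-Weinreb amide
Product: 3 keto amide (one amide turned into an acetyl group)
Conditions: MeMgBr (1.1 equiv), THF, −15 °C; aq. NH4Cl
Reagents that add atoms: methylmagnesium bromide, C[Mg]Br
Why: Weinreb ketone synthesis used as a desymmetrisation: the two amides of C2-symmetric 2 are equivalent, the chelated tetrahedral adduct survives until work-up, and one equivalent of Grignard reagent should therefore stop at the single keto amide.

Step 3
Reactants: 3 keto amide
Product: 4 tertiary vinyl carbinol (both C2 epimers)
Conditions: vinylMgBr (1.1 equiv), THF, −78 °C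
Reagents that add atoms: vinylmagnesium bromide, C=C[Mg]Br
Why: Grignard 1,2-addition picks the α-alkoxy ketone, far more electrophilic than the Weinreb amide at −78 °C, and the new carbinol centre C2 needs no control because step 8 erases it.

Step 4
Reactants: 4 tertiary vinyl carbinol
Product: 5 hydroxy aldehyde (C5 as CHO)
Conditions: DIBAL-H (2.2 equiv), THF, −78 °C; Rochelle salt
Reagents that add atoms: none
Why: Weinreb amide reduction stops at the aldehyde because the aluminium chelate collapses only on work-up, the first equivalent of DIBAL-H merely masking the tertiary alcohol as its aluminium alkoxide.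

Step 5
Reactants: 6 4-methylpent-3-enoic acid
Product: 8 N-methoxy-N,4-dimethylpent-3-enamide, via acylimidazole 7 (not isolated)
Conditions: CDI, CH2Cl2, rt; then MeNH(OMe)·HCl
Reagents that add atoms: N,O-dimethylhydroxylamine hydrochloride, CNOC.Cl
Why: Acylimidazole activation and aminolysis (Weinreb amide formation) run under near-neutral conditions that should keep the β,γ-double bond out of conjugation.

Step 6
Reactants: 8 N-methoxy-N,4-dimethylpent-3-enamide
Product: 9 6-methylhepta-1,5-dien-3-one (prenyl vinyl ketone)
Conditions: vinylMgBr, THF, 0 °C; inverse quench into cold aq. HCl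
Reagents that add atoms: vinylmagnesium bromide, C=C[Mg]Br
Why: Weinreb ketone synthesis, with an inverse quench into cold acid so that the released amine cannot add to the vinyl ketone and the skipped double bond is not conjugated.

Step 7
Reactants: 5 hydroxy aldehyde; 9 prenyl vinyl ketone
Product: 10 Morita–Baylis–Hillman diol (C5–OH epimers, C2–OH epimers)
Conditions: DABCO (0.5 equiv), THF–H2O, rt
Reagents that add atoms: none
Why: Morita–Baylis–Hillman reaction of a reactive α-alkoxy aldehyde with a vinyl ketone; the new carbinol centre C5 is formed without control and is erased in step 8, while any base-induced epimerisation at C6 is self-correcting because the trans-dioxolane is the stable isomer.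

Step 8
Reactants: 10 Morita–Baylis–Hillman diol
Product: 11 bis(allylic bromide) (E/Z mixture)
Conditions: PBr3, pyridine (cat.), Et2O, −10 °C
Reagents that add atoms: phosphorus tribromide, BrP(Br)Br
Why: Allylic bromination with transposition (SN2') acts on both carbinols at once: the tertiary vinyl carbinol gives the primary 3-methylallyl bromide (C4–Br), the Morita–Baylis–Hillman alcohol gives the 2-(bromomethyl)enone, and both uncontrolled stereocentres vanish.

Step 9
Reactants: 11 bis(allylic bromide)
Product: 13 trans-fused cyclohexene acetonide, via allylnickel bromide 12 (not isolated)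
Conditions: Ni(cod)2 (1.5 equiv), DMF, 25 °C, slow addition of 11 (final 2 mM)
Reagents that add atoms: none
Why: Ni(0) inserts into the more activated 2-acylallyl C–Br bond to give η3-allylnickel bromide 12, which takes up the second allylic bromide of the same molecule and releases NiBr2 by allyl–allyl reductive elimination; the closest known reaction type is the nickel(0)-mediated reductive cyclisation of α,ω-bis(allylic bromides), which turns 1,8-dibromoocta-2,6-diene mainly into 4-vinylcyclohexene. The single ring closed is the six-membered carbocycle, joined head-to-tail between the CH2 terminus C4 of the methyl-substituted allyl unit and the substituted terminus C5 of the acylallyl unit, endo for the first unit (C2=C3 ends inside the ring) and exo for the second (C7=CH2 ends outside). The new stereocentre C5 is controlled by the tartrate-derived centres C1 and C6: the trans-fused dioxolane fixes both C–O bonds equatorial in the chair-like closure and the bulky acylvinyl group should take the third equatorial site, trans to O–C6 and cis to O–C1. Fast η3–η1–η3 (syn–anti) exchange in DMF erases the E/Z information of both arms, so only the anti-configured allyl unit that can reach C5 is drained and the isomer mixture converges on one product. The step needs six-ring over eight-ring (CH2-to-CH2), quaternary-carbon (C2-to-CH2) and cyclobutane (C2-to-C5) coupling, which is secured by the two-atom tether, by the strain of a Z,Z-cyclooctadiene trans-fused to the dioxolane and by the steric cost of bonding at the fully substituted C2. High dilution suppresses intermolecular coupling, and the ketone, the prenyl double bond and the acetal are inert to allylnickel halides at 25 °C.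

Step 10
Reactants: 13 trans-fused cyclohexene acetonide
Product: 14 trans-1,6-diol
Conditions: AcOH–H2O 4:1, 40 °C
Reagents that add atoms: none
Why: Acid-catalysed acetal hydrolysis, eased by the strain of the trans-fused dioxolane, under conditions too mild to ionise the allylic C1–O bond or to conjugate the skipped enone.

Step 11
Reactants: 14 trans-1,6-diol
Product: 15 epoxy diol (epoxide cis to C1–OH and to the side chain)
Conditions: VO(acac)2 (5 mol %), t-BuOOH, CH2Cl2, 0 °C
Reagents that add atoms: tert-butyl hydroperoxide, CC(C)(C)OO
Why: Hydroxyl-directed vanadium-catalysed epoxidation: the allylic C1–OH delivers the peroxide oxygen to its own face of C2=C3, which sets C2 and C3 cis to the side chain, while the electron-poor C7=CH2 bond and the undirected prenyl double bond react much more slowly.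

Step 12
Reactants: 15 epoxy diol; 16 tigloyl chloride
Product: 17 C6 mono-tiglate
Conditions: pyridine, DMAP (cat.), CH2Cl2, −20 °C
Reagents that add atoms: none
Why: Kinetically controlled regioselective acylation: C6–OH lies between two CH groups, whereas C1–OH is neopentyl-like next to the fully substituted epoxide carbon C2 and hydrogen-bonded to the cis epoxide oxygen, so the acid chloride should take C6–OH.

Step 13
Reactants: 17 C6 mono-tiglate
Product: 18 epoxy ketone with prenyl ketone side chain
Conditions: Dess–Martin periodinane, CH2Cl2, 0 °C to rt
Reagents that add atoms: none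
Why: Dess–Martin oxidation turns the remaining C1 carbinol into the ketone under neutral conditions that spare the epoxide, the ester and the skipped enone, and C6 keeps its stable equatorial ester.

Step 14
Reactants: 18 epoxy ketone
Product: 19 CNP0284595.1 (target)
Conditions: O2, tetraphenylporphyrin (cat.), visible light, CH2Cl2, −20 °C
Reagents that add atoms: oxygen, O=O
Why: Schenck ene reaction: singlet oxygen attacks only the electron-rich trisubstituted C10=C11 bond, and abstraction of the activated C9–H on the more crowded side places the hydroperoxide on tertiary C11 and the new E double bond in conjugation with C8=O.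

Compound list

1 | dimethyl (4R,5R)-2,2-dimethyl-1,3-dioxolane-4,5-dicarboxylate (dimethyl 2,3-O-isopropylidene-L-tartrate) | COC(=O)[C@@H]1OC(C)(C)O[C@H]1C(=O)OC | starting material
2 | (4R,5R)-N,N'-dimethoxy-N,N',2,2-tetramethyl-1,3-dioxolane-4,5-dicarboxamide | CON(C)C(=O)[C@@H]1OC(C)(C)O[C@H]1C(=O)N(C)OC | intermediate
3 | (4R,5R)-5-acetyl-N-methoxy-N,2,2-trimethyl-1,3-dioxolane-4-carboxamide | CC(=O)[C@@H]1OC(C)(C)O[C@H]1C(=O)N(C)OC | intermediate
4 | trans-dioxolane (configuration of 1) bearing a 2-hydroxybut-3-en-2-yl group and the Weinreb amide, both carbinol epimers | C=CC(C)(O)[C@@H]1OC(C)(C)O[C@H]1C(=O)N(C)OC | intermediate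
5 | trans-dioxolane (configuration of 1) bearing the 2-hydroxybut-3-en-2-yl group and a formyl group | C=CC(C)(O)[C@@H]1OC(C)(C)O[C@H]1C=O | intermediate
6 | 4-methylpent-3-enoic acid | CC(C)=CCC(=O)O | starting material
7 | 1-(4-methylpent-3-enoyl)imidazole | CC(C)=CCC(=O)n1ccnc1 | intermediate
8 | N-methoxy-N,4-dimethylpent-3-enamide | CC(C)=CCC(=O)N(C)OC | intermediate
9 | 6-methylhepta-1,5-dien-3-one | C=CC(=O)CC=C(C)C | intermediate
10 | Morita–Baylis–Hillman diol: trans-dioxolane bearing the 2-hydroxybut-3-en-2-yl group and a CH(OH)–C(=CH2)–C(=O)–CH2CH=C(CH3)2 group, carbinol epimers | C=CC(C)(O)[C@@H]1OC(C)(C)O[C@H]1C(O)C(=C)C(=O)CC=C(C)C | intermediate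
11 | bis(allylic bromide): trans-dioxolane bearing a 4-bromobut-2-en-2-yl arm and a CH=C(CH2Br)–C(=O)–CH2CH=C(CH3)2 arm, E/Z mixture | BrCC=C(C)[C@@H]1OC(C)(C)O[C@H]1C=C(CBr)C(=O)CC=C(C)C | intermediate
12 | allylnickel(II) bromide of the 2-acylallyl arm of 11 (drawn in its η1 form) | BrCC=C(C)[C@@H]1OC(C)(C)O[C@H]1C=C(C[Ni]Br)C(=O)CC=C(C)C | intermediate
13 | 2-methylcyclohex-2-ene-1,6-diol acetonide (trans-fused) bearing the 6-methyl-3-oxohepta-1,5-dien-2-yl group at C5; side chain and O–C1 on one face, O–C6 on the other | C=C(C(=O)CC=C(C)C)[C@@H]1CC=C(C)[C@@H]2OC(C)(C)O[C@@H]12 | intermediate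
14 | trans-2-methyl-5-(6-methyl-3-oxohepta-1,5-dien-2-yl)cyclohex-2-ene-1,6-diol; C1–OH cis and C6–OH trans to the side chain | C=C(C(=O)CC=C(C)C)[C@@H]1CC=C(C)[C@H](O)[C@H]1O | intermediate
15 | 2,3-epoxide of 14, epoxide oxygen cis to C1–OH and to the side chain | C=C(C(=O)CC=C(C)C)[C@@H]1C[C@@H]2O[C@]2(C)[C@H](O)[C@H]1O | intermediate
16 | (E)-2-methylbut-2-enoyl chloride (tigloyl chloride) | ClC(=O)/C(C)=C/C | starting material
17 | C6 O-tigloyl ester of 15, C1–OH free | C=C(C(=O)CC=C(C)C)[C@@H]1C[C@@H]2O[C@]2(C)[C@H](O)[C@H]1OC(=O)/C(C)=C/C | intermediate
18 | (2S,3S,5S,6S)-2,3-epoxy-2-methyl-5-(6-methyl-3-oxohepta-1,5-dien-2-yl)-1-oxocyclohexan-6-yl tiglate | C=C(C(=O)CC=C(C)C)[C@@H]1C[C@@H]2O[C@]2(C)C(=O)[C@H]1OC(=O)/C(C)=C/C | intermediate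
19 | CNP0284595.1: (2S,3S,5S,6S)-2,3-epoxy-5-[(4E)-6-hydroperoxy-6-methyl-3-oxohepta-1,4-dien-2-yl]-2-methyl-1-oxocyclohexan-6-yl tiglate | C=C(C(=O)/C=C/C(C)(C)OO)[C@@H]1C[C@@H]2O[C@]2(C)C(=O)[C@H]1OC(=O)/C(C)=C/C | target

Total step count: 14. Longest linear sequence: 12 steps (steps 1–4 and 7–14).

Steps most likely to fail

Step 9. The closure may drift to head-to-head coupling (eight-membered ring). It may also suffer intermolecular oligomerisation, or loss of the neighbouring alkoxide from an allylnickel species. The fallback replaces the reductive coupling of two electrophiles by a polar cation–allylmetal cyclisation; it sets out from 10 and comes back at 13. Selective acetylation of the secondary carbinol of 10 (Ac2O, pyridine; the tertiary alcohol stays free) gives the Morita–Baylis–Hillman acetate F1. SN2' displacement with a tributylstannylcuprate gives the 2-acylallylstannane F2. BF3·OEt2 at −78 °C then ionises the tertiary allylic alcohol, and the allylstannane captures the CH2 terminus of the allyl cation in an SE2' closure, with loss of the tin group, to give 13.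

Step 12. The acid chloride may discriminate poorly between the two secondary hydroxyl groups. Double acylation or acyl migration may also occur. The fallback is a protecting-group detour that sets out from 15 and comes back at 17. Exhaustive silylation (TESOTf, 2,6-lutidine) gives the bis(triethylsilyl) ether F3. Mild acid (AcOH–THF–H2O) removes the less hindered C6 silyl group first and gives the C1 mono-silyl ether F4. Acylation with 16 then has only one free hydroxyl group and gives the silylated tiglate F5. HF·pyridine frees C1–OH to give 17.

Step 14. Hydrogen abstraction from the geminal methyl groups may compete with abstraction from C9. That would put the hydroperoxide on C10 (poor regioselectivity of the ene reaction). The fallback replaces the singlet-oxygen ene reaction by a ground-state autoxidation; it sets out from 18 and comes back at 19. A mild amine base (Et3N, O2, CH2Cl2) deprotonates only the doubly activated C9–H. The extended dienolate takes up triplet oxygen at its γ-carbon C11, the known course of base-promoted autoxidation of β,γ-unsaturated ketones to γ-hydroperoxy enones. No further compound is made on the way.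

Further compounds
F1 | step 9 | Morita–Baylis–Hillman acetate of 10 (secondary O-acetyl, tertiary OH free) | C=CC(C)(O)[C@@H]1OC(C)(C)O[C@H]1C(OC(C)=O)C(=C)C(=O)CC=C(C)C
F2 | step 9 | 2-acylallylstannane with free tertiary vinyl carbinol | C=CC(C)(O)[C@@H]1OC(C)(C)O[C@H]1C=C(C[Sn](CCCC)(CCCC)CCCC)C(=O)CC=C(C)C
F3 | step 12 | bis(triethylsilyl) ether of 15 | C=C(C(=O)CC=C(C)C)[C@@H]1C[C@@H]2O[C@]2(C)[C@H](O[Si](CC)(CC)CC)[C@H]1O[Si](CC)(CC)CC
F4 | step 12 | C1 mono(triethylsilyl) ether of 15 | C=C(C(=O)CC=C(C)C)[C@@H]1C[C@@H]2O[C@]2(C)[C@H](O[Si](CC)(CC)CC)[C@H]1O
F5 | step 12 | C1 triethylsilyl ether of 17 | C=C(C(=O)CC=C(C)C)[C@@H]1C[C@@H]2O[C@]2(C)[C@H](O[Si](CC)(CC)CC)[C@H]1OC(=O)/C(C)=C/C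
F0 | step 14 | none | none
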